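The 2-methoxy-4-pyranone (ring atoms O1, C2(OMe), C3(Me), C4(=O), C5(Me), C6 bearing the C11 chain) is disconnected at O1–C2 and C5–C6. C2–C5, with both methyls and the methoxy group, come from a 1,1-dimethoxy-2-methyl-3-silyloxypenta-1,3-diene. O1 and C6 come from a C12 aldehyde that carries the (S)-carbinol, set from (S)-propylene oxide, as a silyl ether. One Lewis-acid cyclocondensation forms both bonds, closes the ring and delivers the C2 methoxy from the acetal carbon, so no hydroxypyranone needs regioselective O-methylation. Dehydrogenation across C5–C6, desilylation and acetylation finish the synthesis.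

Key step: step 7

Remark: the C6 side chain has eleven carbons (nine CH2, the oxygenated CH, one CH3), so the aldehyde partner must have twelve carbons (formyl carbon, nine CH2, CH(O), CH3) and its alkene precursor thirteen (vinyl group, nine CH2, CH(O), CH3); the alcohol is carried as its TBS ether and acetylated last, because an acetate CH3 would compete with ring C5–H for the amide base in step 8; ring atoms are numbered as in the target in all Why lines.

Step 1
Reactants: 1 trimethyl orthopropionate (1,1,1-trimethoxypropane)
Product: 2 1,1-dimethoxyprop-1-ene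
Conditions: TMSOTf (1.1 equiv), iPr2NEt (1.3 equiv), CH2Cl2, −20 °C → rt; pentane, filter, distil
Reagents that add atoms: none
Why: The silyl triflate removes one methoxide as MeOSiMe3 and the hindered amine takes the α-proton of the dimethoxycarbenium ion, a silyl-triflate/amine elimination of methanol from an orthoester that should give the volatile ketene acetal.

Step 2
Reactants: 2 1,1-dimethoxyprop-1-ene (2.2 equiv); 3 propanoyl chloride
Product: 4 1,1-dimethoxy-2-methylpent-1-en-3-one
Conditions: 3 added to 2, Et2O, 0 °C → rt; distil under reduced pressure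
Reagents that add atoms: none
Why: Electrophilic C-acylation of the nucleophilic ketene-acetal carbon, in which the acylated dimethoxycarbenium chloride gives its α-proton to a second molecule of 2 (which ends as methyl propanoate and chloromethane), so no amine is present that could turn 3 into methylketene, and the methyl on the acylated carbon prevents a second acylation.

Step 3
Reactants: 4 1,1-dimethoxy-2-methylpent-1-en-3-one
Product: 6 1,1-dimethoxy-2-methyl-3-(trimethylsilyloxy)penta-1,3-diene (E/Z mixture at the silyl enol ether), via lithium enolate 5 (not isolated)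
Conditions: LiN(iPr)2 (1.1 equiv), THF, −78 °C; Me3SiCl (1.2 equiv), −78 → 0 °C; pentane, filter, bulb-to-bulb distil
Reagents that add atoms: chlorotrimethylsilane, C[Si](C)(C)Cl
Why: Kinetic enolisation at the only acidic position (the CH2 of the ethyl ketone) followed by O-silylation of the enolate, a standard silyl enol ether synthesis whose alkene geometry is immaterial because the ring centres derived from it later become sp2.

Step 4
Reactants: 7 10-bromodec-1-ene; 8 (S)-propylene oxide
Product: 10 (S)-tridec-12-en-2-ol, via dec-9-enylmagnesium bromide 9 (not isolated)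
Conditions: Mg, THF, rt → 40 °C; then CuI (0.1 equiv), 8, −30 → 0 °C; aq NH4Cl
Reagents that add atoms: none
Why: Copper-catalysed Grignard opening of the terminal epoxide at its unsubstituted CH2 (SN2) joins the C10 alkenyl unit to the C3 epoxide to give the C13 alkenol without making or breaking a bond at the stereocentre, so the (S) configuration of 8 becomes C2 of 10.

Step 5
Reactants: 10 (S)-tridec-12-en-2-ol
Product: 11 (S)-tert-butyldimethyl(tridec-12-en-2-yloxy)silane
Conditions: TBSCl (1.2 equiv), imidazole (2.5 equiv), DMF, rt
Reagents that add atoms: tert-butylchlorodimethylsilane, CC(C)(C)[Si](C)(C)Cl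
Why: Imidazole-mediated silylation of a secondary alcohol gives an ether with no acidic C–H that should withstand ozone, ZnCl2 and lithium amide.

Step 6
Reactants: 11 (S)-tert-butyldimethyl(tridec-12-en-2-yloxy)silane
Product: 13 (11S)-11-(tert-butyldimethylsilyloxy)dodecanal, via ozonide 12 (not isolated)
Conditions: O3, CH2Cl2, −78 °C; then PPh3 (1.2 equiv), −78 °C → rt
Reagents that add atoms: ozone, [O-][O+]=O
Why: Ozonolysis of the terminal alkene with reductive work-up removes the terminal carbon as formaldehyde and leaves the remote silyl ether and stereocentre untouched.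

Step 7
Reactants: 6 1,1-dimethoxy-2-methyl-3-(trimethylsilyloxy)penta-1,3-diene (1.5 equiv); 13 (11S)-11-(tert-butyldimethylsilyloxy)dodecanal
Product: 15 2-[(10S)-10-(tert-butyldimethylsilyloxy)undecyl]-6-methoxy-3,5-dimethyl-2,3-dihydro-4H-pyran-4-one (mixture at the two ring centres), via cycloadduct 14 (not isolated)
Conditions: ZnCl2 (1.0 equiv, 1 M in Et2O), CH2Cl2, −20 °C → rt; then PPTS (0.1 equiv), rt
Reagents that add atoms: none
Why: ZnCl2 activates the aldehyde; the enol-ether terminus of 6 (future C5) bonds to the formyl carbon (future C6) and the aldehyde oxygen (future O1) bonds to the acetal carbon of 6 (future C2), either in one concerted hetero-Diels–Alder event or as a Mukaiyama-type aldol addition whose zinc alkoxide then closes on the dimethoxy-bearing carbon of the O-silylated enone, and the resulting orthoester-type silyl enol ether 14 expels MeOSiMe3 (completed by catalytic PPTS) to give the vinylogous carbonate 15. The closest known reaction type is the Lewis-acid cyclocondensation of 1-alkoxy- and 1,1-dialkoxy-3-silyloxy dienes with aldehydes to 2,3-dihydropyran-4-ones. The six-membered ring closes as a [4+2] cycloaddition (in the stepwise variant as a 6-endo-trig addition–elimination at the ketene-acetal carbon). Two ring stereocentres (C5 and C6) are created without control and none is needed, because step 8 makes both sp2, while the remote (S)-carbinol centre is not touched. The one selectivity required is regiochemical and is secured by the diene itself: its oxygen-free terminus is the vinylogous nucleophilic end of both the ketene acetal and the silyl enol ether, attack through the methyl-bearing ketene-acetal carbon would have to form a quaternary centre, and only the acetal carbon carries a leaving group for ring closure. The unbranched aldehyde, the TBS ether and the methoxy enol ether of 15 should all tolerate anhydrous ZnCl2.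

Step 8
Reactants: 15 2-[(10S)-10-(tert-butyldimethylsilyloxy)undecyl]-6-methoxy-3,5-dimethyl-2,3-dihydro-4H-pyran-4-one
Product: 18 2-[(10S)-10-(tert-butyldimethylsilyloxy)undecyl]-6-methoxy-3,5-dimethyl-4H-pyran-4-one, via lithium enolate 16 (not isolated), via silyl dienol ether 17 (not isolated)
Conditions: LiN(iPr)2 (1.15 equiv), THF, −78 °C; Me3SiCl (1.3 equiv), −78 °C; DDQ (1.5 equiv), THF, −78 → −20 °C; aq NaHCO3
Reagents that add atoms: none
Why: LiN(iPr)2 removes the only acidic hydrogen (C5–H), silylation gives the 2H-pyran-type dienol ether 17, and DDQ abstracts hydride from C6–H because that alone produces an aromatic 4-silyloxy-2-methoxypyrylium ion, which loses the silyl group to the pyranone (DDQ dehydrogenation of a silyl enol ether); the sequence is kept at −78 °C so that 17 has no time for electrocyclic ring opening, and both uncontrolled ring stereocentres disappear here.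

Step 9
Reactants: 18 2-[(10S)-10-(tert-butyldimethylsilyloxy)undecyl]-6-methoxy-3,5-dimethyl-4H-pyran-4-one
Product: 19 2-[(10S)-10-hydroxyundecyl]-6-methoxy-3,5-dimethyl-4H-pyran-4-one
Conditions: HF·pyridine, pyridine, THF, 0 °C → rt
Reagents that add atoms: none
Why: Fluoride-driven cleavage of the secondary TBS ether under buffered conditions should leave the methoxypyranone and the carbinol configuration unchanged.

Step 10
Reactants: 19 2-[(10S)-10-hydroxyundecyl]-6-methoxy-3,5-dimethyl-4H-pyran-4-one
Product: 20 (2S)-11-(6-methoxy-3,5-dimethyl-4-oxo-4H-pyran-2-yl)undecan-2-yl acetate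
Conditions: Ac2O (1.5 equiv), pyridine, DMAP (0.05 equiv), CH2Cl2, rt
Reagents that add atoms: acetic anhydride, CC(=O)OC(C)=O
Why: DMAP-catalysed O-acetylation acylates the oxygen without breaking the C–O bond, so the (S) configuration is retained and the target results.

Compound list
1 | trimethyl orthopropionate (1,1,1-trimethoxypropane) | CCC(OC)(OC)OC | starting material
2 | 1,1-dimethoxyprop-1-ene | CC=C(OC)OC | intermediate
3 | propanoyl chloride | CCC(Cl)=O | starting material
4 | 1,1-dimethoxy-2-methylpent-1-en-3-one | CCC(=O)C(C)=C(OC)OC | intermediate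
5 | lithium 1,1-dimethoxy-2-methylpenta-1,3-dien-3-olate (not isolated) | [Li]OC(=CC)C(C)=C(OC)OC | intermediate
6 | 1,1-dimethoxy-2-methyl-3-(trimethylsilyloxy)penta-1,3-diene (E/Z mixture at C3=C4) | COC(OC)=C(C)C(O[Si](C)(C)C)=CC | intermediate
7 | 10-bromodec-1-ene | C=CCCCCCCCCBr | starting material
8 | (S)-propylene oxide ((S)-2-methyloxirane) | C[C@H]1CO1 | starting material
9 | dec-9-enylmagnesium bromide (not isolated) | C=CCCCCCCCC[Mg]Br | intermediate
10 | (S)-tridec-12-en-2-ol | C=CCCCCCCCCC[C@H](C)O | intermediate
11 | (S)-tert-butyldimethyl(tridec-12-en-2-yloxy)silane | C=CCCCCCCCCC[C@H](C)O[Si](C)(C)C(C)(C)C | intermediate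
12 | 3-[(10S)-10-(tert-butyldimethylsilyloxy)undecyl]-1,2,4-trioxolane (ozonide, mixture at the ring carbon, not isolated) | O1OC(CCCCCCCCC[C@H](C)O[Si](C)(C)C(C)(C)C)OC1 | intermediate
13 | (11S)-11-(tert-butyldimethylsilyloxy)dodecanal | O=CCCCCCCCCC[C@H](C)O[Si](C)(C)C(C)(C)C | intermediate
14 | 2-[(10S)-10-(tert-butyldimethylsilyloxy)undecyl]-6,6-dimethoxy-3,5-dimethyl-4-(trimethylsilyloxy)-3,6-dihydro-2H-pyran (mixture at C2 and C3, not isolated) | COC1(OC)OC(CCCCCCCCC[C@H](C)O[Si](C)(C)C(C)(C)C)C(C)C(O[Si](C)(C)C)=C1C | intermediate
15 | 2-[(10S)-10-(tert-butyldimethylsilyloxy)undecyl]-6-methoxy-3,5-dimethyl-2,3-dihydro-4H-pyran-4-one (mixture at C2 and C3 of the ring) | COC1=C(C)C(=O)C(C)C(CCCCCCCCC[C@H](C)O[Si](C)(C)C(C)(C)C)O1 | intermediate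
16 | lithium 2-[(10S)-10-(tert-butyldimethylsilyloxy)undecyl]-6-methoxy-3,5-dimethyl-2H-pyran-4-olate (mixture at C2, not isolated) | [Li]OC1=C(C)C(CCCCCCCCC[C@H](C)O[Si](C)(C)C(C)(C)C)OC(OC)=C1C | intermediate
17 | 2-[(10S)-10-(tert-butyldimethylsilyloxy)undecyl]-6-methoxy-3,5-dimethyl-4-(trimethylsilyloxy)-2H-pyran (mixture at C2, not isolated) | C[Si](C)(C)OC1=C(C)C(CCCCCCCCC[C@H](C)O[Si](C)(C)C(C)(C)C)OC(OC)=C1C | intermediate
18 | 2-[(10S)-10-(tert-butyldimethylsilyloxy)undecyl]-6-methoxy-3,5-dimethyl-4H-pyran-4-one | COc1oc(CCCCCCCCC[C@H](C)O[Si](C)(C)C(C)(C)C)c(C)c(=O)c1C | intermediate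
19 | 2-[(10S)-10-hydroxyundecyl]-6-methoxy-3,5-dimethyl-4H-pyran-4-one | COc1oc(CCCCCCCCC[C@H](C)O)c(C)c(=O)c1C | intermediate
20 | (2S)-11-(6-methoxy-3,5-dimethyl-4-oxo-4H-pyran-2-yl)undecan-2-yl acetate | COc1oc(CCCCCCCCC[C@H](C)OC(C)=O)c(C)c(=O)c1C | target

Total step count: 10 (steps 1–3 to the diene, steps 4–6 to the aldehyde, steps 7–10 union and finish).
Longest linear sequence: 7 steps (4, 5, 6, 7, 8, 9, 10).

Steps most likely to fail

1. Step 7. What may go wrong: protodesilylation or hydrolysis of the very electron-rich diene before it meets the aldehyde, C–C bond formation at the methyl-bearing ketene-acetal carbon in place of the enol-ether terminus, or hydrolytic loss of the enol-ether methoxy group during closure or work-up. The fallback sets out from aldehyde 13 and changes the ring construction to a tricarbonyl cyclisation. The dianion of methyl 2-methyl-3-oxopentanoate (NaH, then n-BuLi, THF, 0 → −78 °C) would add through its terminal carbanion to 13 to give methyl (15S)-15-(tert-butyldimethylsilyloxy)-5-hydroxy-2,4-dimethyl-3-oxohexadecanoate F1. Dess–Martin periodinane would oxidise it to methyl (15S)-15-(tert-butyldimethylsilyloxy)-2,4-dimethyl-3,5-dioxohexadecanoate F2. DBU in toluene would close this with loss of methanol to 6-[(10S)-10-(tert-butyldimethylsilyloxy)undecyl]-4-hydroxy-3,5-dimethyl-2H-pyran-2-one F3. MeOTf in CH2Cl2 would then methylate the lactone carbonyl oxygen, which after loss of a proton gives the 2-methoxy-4-pyranone 18. The route is rejoined at 18, so steps 7 and 8 are both replaced.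

2. Step 8. What may go wrong: electrocyclic opening of the 2H-pyran-type silyl dienol ether (or β-elimination of the enolate with cleavage of the ring C6–O1 bond) to an acyclic dienoate faster than hydride transfer to DDQ, or incomplete deprotonation of the tertiary C5–H. The fallback sets out from aldehyde 13 and brings C6 in at the ketone oxidation level, so no dehydrogenation is needed. Pinnick oxidation (NaClO2, NaH2PO4, 2-methylbut-2-ene, t-BuOH/H2O) would give (11S)-11-(tert-butyldimethylsilyloxy)dodecanoic acid F4. 1,1'-Carbonyldiimidazole in THF would convert it into (11S)-11-(tert-butyldimethylsilyloxy)-1-(1H-imidazol-1-yl)dodecan-1-one F5. Addition of this acyl imidazole to two equivalents of lithium enolate 5 (made from 4 as in step 3) at −78 °C would give, by C-acylation, (15S)-15-(tert-butyldimethylsilyloxy)-1,1-dimethoxy-2,4-dimethylhexadec-1-ene-3,5-dione F6. The enol oxygen of its chain-side ketone would close on the dimethoxy-bearing carbon with loss of methanol (PPTS, CH2Cl2, rt) to give pyranone 18, where the route is rejoined.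

3. Step 2. What may go wrong: demethylation of the acylated dimethoxycarbenium chloride by chloride (giving the β-keto ester in place of the acyl ketene acetal) or acid-induced oligomerisation of the ketene acetal. The fallback sets out from propanoyl chloride 3 and builds 4 without a ketene acetal, which also makes step 1 unnecessary. AlCl3-promoted acylation of 1,1-dichloroprop-1-ene (CH2Cl2, 0 °C) would give 1,1,1-trichloro-2-methylpentan-3-one F7. Et3N would remove HCl to give 1,1-dichloro-2-methylpent-1-en-3-one F8. NaOMe (2.2 equiv) in MeOH at 0 °C would replace both vinylic chlorides by addition–elimination to give 4, where the route is rejoined.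

Further compounds
F1 | step 7 | methyl (15S)-15-(tert-butyldimethylsilyloxy)-5-hydroxy-2,4-dimethyl-3-oxohexadecanoate | COC(=O)C(C)C(=O)C(C)C(O)CCCCCCCCC[C@H](C)O[Si](C)(C)C(C)(C)C
F2 | step 7 | methyl (15S)-15-(tert-butyldimethylsilyloxy)-2,4-dimethyl-3,5-dioxohexadecanoate | COC(=O)C(C)C(=O)C(C)C(=O)CCCCCCCCC[C@H](C)O[Si](C)(C)C(C)(C)C
F3 | step 7 | 6-[(10S)-10-(tert-butyldimethylsilyloxy)undecyl]-4-hydroxy-3,5-dimethyl-2H-pyran-2-one | Cc1c(O)c(C)c(CCCCCCCCC[C@H](C)O[Si](C)(C)C(C)(C)C)oc1=O
F4 | step 8 | (11S)-11-(tert-butyldimethylsilyloxy)dodecanoic acid | OC(=O)CCCCCCCCC[C@H](C)O[Si](C)(C)C(C)(C)C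
F5 | step 8 | (11S)-11-(tert-butyldimethylsilyloxy)-1-(1H-imidazol-1-yl)dodecan-1-one | O=C(CCCCCCCCC[C@H](C)O[Si](C)(C)C(C)(C)C)n1ccnc1
F6 | step 8 | (15S)-15-(tert-butyldimethylsilyloxy)-1,1-dimethoxy-2,4-dimethylhexadec-1-ene-3,5-dione | COC(OC)=C(C)C(=O)C(C)C(=O)CCCCCCCCC[C@H](C)O[Si](C)(C)C(C)(C)C
F7 | step 2 | 1,1,1-trichloro-2-methylpentan-3-one | CCC(=O)C(C)C(Cl)(Cl)Cl
F8 | step 2 | 1,1-dichloro-2-methylpent-1-en-3-one | CCC(=O)C(C)=C(Cl)Cl
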